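**Retrosynthetic overview**

- The strategy rests on one feature of the indane. The cyclopentane ring (C1, C2, C3, C3a, C7a) is read as a one-carbon ring expansion of a 3,3-dimethylcyclobutane spiro-fused at C3a. The C6 carbon substituent, para to C3a, sits where a dienone oxygen was.
- The C1–C7a bond and the arene therefore come from a dienone–phenol rearrangement of spiro[3.5]nona-5,8-dien-7-one 18 to phenol 19.
- After the rearrangement, the C6 phenol becomes a triflate, then CH2OH by Stille hydroxymethylation, then the butanoate. The C4 acetoxymethyl and C5 chloroethyl groups are already in place.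
- Dienone 18 comes from spiro enone 9 by conjugate hydroxymethylation at C5 (silylmethyl copper addition, Tamao oxidation), acetylation and two dehydrogenations.
- Enone 9 comes from a Robinson annulation of 3,3-dimethylcyclobutanecarbaldehyde 3 with 6-chlorohex-1-en-3-one 7. Ring order: cyclobutane (bought), cyclohexenone (step 5), cyclopentane and arene together (step 11).

Key step: step 11

Assumption: the target has no stereocentre. Compounds 12–16 are racemic, and 13–15 may form as cis/trans mixtures at C5/C6 (trans drawn). This is of no consequence because both carbons become sp2 in steps 9 and 10.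

**Route**

Step 1
Reactants: 1 3,3-dimethylcyclobutane-1-carboxylic acid
Product: 2 (3,3-dimethylcyclobutyl)methanol
Conditions: LiAlH4, THF, 0 °C to reflux; aqueous work-up
Reagents that add atoms: none
Why: Hydride reduction of a carboxylic acid to the primary alcohol is standard and leaves the cyclobutane untouched.

Step 2
Reactants: 2 (3,3-dimethylcyclobutyl)methanol
Product: 3 3,3-dimethylcyclobutane-1-carbaldehyde
Conditions: TEMPO (cat.), KBr (cat.), aq. NaOCl, NaHCO3, CH2Cl2, 0 °C
Reagents that add atoms: none
Why: The Anelli oxidation (TEMPO-catalysed hypochlorite oxidation) should stop at the aldehyde and leaves only aqueous salts, so the volatile aldehyde can be carried on as a dried solution or distilled.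

Step 3
Reactants: 4 4-chlorobutanoyl chloride
Product: 5 4-chloro-N-methoxy-N-methylbutanamide
Conditions: MeNH(OMe)·HCl, pyridine, CH2Cl2, 0 °C to rt
Reagents that add atoms: N,O-dimethylhydroxylamine hydrochloride, CNOC.Cl
Why: N-Acylation by the acid chloride gives the Weinreb amide, and the primary chloride is not displaced by the weakly nucleophilic amine at this temperature.

Step 4
Reactants: 5 4-chloro-N-methoxy-N-methylbutanamide; 6 vinylmagnesium bromide
Product: 7 6-chlorohex-1-en-3-one
Conditions: THF, 0 °C; inverse quench into cold 2 M HCl; trace of BHT, used promptly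
Reagents that add atoms: none
Why: In the Weinreb ketone synthesis the chelated tetrahedral adduct prevents over-addition, and the acidic inverse quench keeps the released amine protonated so that it cannot add to the vinyl ketone.

Step 5
Reactants: 3 3,3-dimethylcyclobutane-1-carbaldehyde; 7 6-chlorohex-1-en-3-one
Product: 9 6-(2-chloroethyl)-2,2-dimethylspiro[3.5]non-5-en-7-one, via keto aldehyde 8 (not isolated)
Conditions: conc. H2SO4 (cat.), toluene, 45 °C, then reflux (Dean–Stark)
Reagents that add atoms: none
Why: In this acid-catalysed Robinson annulation the enol of the α-branched aldehyde adds to the protonated vinyl ketone (Michael addition) and sets the spiro quaternary carbon, then only the chloropropyl-side α-CH2 of the ketone can close a six-membered ring onto the non-enolisable aldehyde (6-(enolendo)-exo-trig aldol condensation), and acid avoids the cyclopropane closure that a γ-chloro ketone suffers with base.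

Step 6
Reactants: 9 6-(2-chloroethyl)-2,2-dimethylspiro[3.5]non-5-en-7-one; 10 (chloromethyl)isopropoxydimethylsilane
Product: 12 {[6-(2-chloroethyl)-2,2-dimethyl-7-(trimethylsilyloxy)spiro[3.5]non-6-en-5-yl]methyl}dimethyl(propan-2-yloxy)silane, via Grignard reagent 11 (not isolated)
Conditions: 10, Mg, THF, reflux; then 9, CuBr·SMe2 (10 mol %), Me3SiCl, THF, −78 to −30 °C; Et3N, pentane, filtration; crude product used directly
Reagents that add atoms: chlorotrimethylsilane, C[Si](C)(C)Cl
Why: Copper-catalysed, Me3SiCl-accelerated conjugate addition of the silylmethyl Grignard reagent (a hydroxymethyl anion equivalent) should form the C5–CH2Si bond, and trapping the enolate as its silyl enol ether keeps it from alkylating the 2-chloroethyl arm; the new C5 centre is racemic and is erased later.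

Step 7
Reactants: 12 {[6-(2-chloroethyl)-2,2-dimethyl-7-(trimethylsilyloxy)spiro[3.5]non-6-en-5-yl]methyl}dimethyl(propan-2-yloxy)silane
Product: 14 trans-6-(2-chloroethyl)-5-(hydroxymethyl)-2,2-dimethylspiro[3.5]nonan-7-one, via silyl ketone 13 (not isolated)
Conditions: KF, KHCO3, 30% H2O2, THF/MeOH, rt
Reagents that add atoms: hydrogen peroxide, OO
Why: Fluoride in methanol cleaves the enol silane to the ketone, and the Tamao oxidation then converts the C–Si(OiPr)Me2 bond to C–OH under mildly basic peroxide conditions that a saturated ketone and a primary chloride tolerate.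

Step 8
Reactants: 14 trans-6-(2-chloroethyl)-5-(hydroxymethyl)-2,2-dimethylspiro[3.5]nonan-7-one
Product: 15 [trans-6-(2-chloroethyl)-2,2-dimethyl-7-oxospiro[3.5]nonan-5-yl]methyl acetate
Conditions: Ac2O, pyridine, DMAP (cat.), CH2Cl2, 0 °C to rt
Reagents that add atoms: acetic anhydride, CC(=O)OC(C)=O
Why: DMAP-catalysed acetylation of the only hydroxyl installs the C4 acetoxymethyl group of the target at a stage where no selectivity question arises.

Step 9
Reactants: 15 [trans-6-(2-chloroethyl)-2,2-dimethyl-7-oxospiro[3.5]nonan-5-yl]methyl acetate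
Product: 17 [6-(2-chloroethyl)-2,2-dimethyl-7-oxospiro[3.5]non-5-en-5-yl]methyl acetate, via silyl enol ether 16 (not isolated)
Conditions: Me3SiOTf, Et3N, CH2Cl2, 0 °C to rt (equilibrating); then Pd(OAc)2 (1.1 equiv), MeCN, rt
Reagents that add atoms: none
Why: Soft enolisation under equilibrating conditions should favour the more substituted C6=C7 enol silane, and in the Saegusa–Ito oxidation palladium adds to C6 on the face opposite the C5 acetoxymethyl group, so the C5 hydrogen is syn for β-hydride elimination to the conjugated tetrasubstituted enone.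

Step 10
Reactants: 17 [6-(2-chloroethyl)-2,2-dimethyl-7-oxospiro[3.5]non-5-en-5-yl]methyl acetate
Product: 18 [6-(2-chloroethyl)-2,2-dimethyl-7-oxospiro[3.5]nona-5,8-dien-5-yl]methyl acetate
Conditions: DDQ, 1,4-dioxane, reflux
Reagents that add atoms: none
Why: DDQ dehydrogenation of a 4,4-disubstituted cyclohex-2-enone is the classical entry to cyclohexa-2,5-dienones: without strong acid the cross-conjugated C7/C8 enol forms and DDQ takes hydride from C9, while acetate and chloride are inert.

Step 11
Reactants: 18 [6-(2-chloroethyl)-2,2-dimethyl-7-oxospiro[3.5]nona-5,8-dien-5-yl]methyl acetate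
Product: 19 [5-(2-chloroethyl)-6-hydroxy-2,2-dimethyl-2,3-dihydro-1H-inden-4-yl]methyl acetate
Conditions: CF3CO2H, CH2Cl2, 0 °C to rt
Reagents that add atoms: none
Why: Protonation of the dienone oxygen gives a hydroxy-substituted cyclohexadienyl cation with positive charge on C5 and C9 next to the spiro carbon; one of the two equivalent cyclobutane CH2 groups shifts from C4 to the hydrogen-bearing C9 and loss of that hydrogen aromatises the ring, which is the acid-catalysed dienone–phenol rearrangement known for 4-spiro-annulated cyclohexa-2,5-dienones. The cyclopentane is closed not by an end-to-end cyclisation but by this suprafacial 1,2-alkyl shift, a cyclobutylcarbinyl-to-cyclopentyl ring expansion that forms the C1–C7a bond and adds release of four-ring strain to the aromatic driving force. No stereocentre is created. The selectivity needed is a shift to C9 and not to C5: C5 carries the inductively withdrawing acetoxymethyl group and is the more hindered terminus, and a shift to it gives a cation that cannot lose a proton, so it can only revert toward the productive channel. The gem-dimethyl group makes both cyclobutane CH2 carbons neopentyl, which shuts off nucleophilic opening of the four-membered ring, and the acid is mild enough to leave the benzylic acetate (meta to the new hydroxyl) and the primary chloride alone.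

Step 12
Reactants: 19 [5-(2-chloroethyl)-6-hydroxy-2,2-dimethyl-2,3-dihydro-1H-inden-4-yl]methyl acetate
Product: 20 [5-(2-chloroethyl)-2,2-dimethyl-6-(trifluoromethanesulfonyloxy)-2,3-dihydro-1H-inden-4-yl]methyl acetate
Conditions: Tf2O, pyridine, CH2Cl2, −78 to 0 °C
Reagents that add atoms: trifluoromethanesulfonic anhydride, O=S(=O)(OS(=O)(=O)C(F)(F)F)C(F)(F)F
Why: Fast O-sulfonylation in a weakly basic medium at low temperature should triflate the phenol before any phenoxide can close onto the ortho 2-chloroethyl arm to a dihydrobenzofuran.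

Step 13
Reactants: 20 [5-(2-chloroethyl)-2,2-dimethyl-6-(trifluoromethanesulfonyloxy)-2,3-dihydro-1H-inden-4-yl]methyl acetate; 21 (tributylstannyl)methanol
Product: 22 [5-(2-chloroethyl)-6-(hydroxymethyl)-2,2-dimethyl-2,3-dihydro-1H-inden-4-yl]methyl acetate
Conditions: Pd(PPh3)4 (10 mol %), LiCl, 1,4-dioxane, 100 °C
Reagents that add atoms: none
Why: In this Stille coupling zerovalent palladium inserts into the aryl C–OTf bond, the α-hydroxymethyl group transfers from tin in preference to butyl, and the neutral conditions leave the acetate and the unactivated primary chloride untouched.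

Step 14
Reactants: 22 [5-(2-chloroethyl)-6-(hydroxymethyl)-2,2-dimethyl-2,3-dihydro-1H-inden-4-yl]methyl acetate
Product: 23 [4-(acetoxymethyl)-5-(2-chloroethyl)-2,2-dimethyl-2,3-dihydro-1H-inden-6-yl]methyl butanoate
Conditions: (PrCO)2O, Et3N, DMAP (cat.), CH2Cl2, 0 °C to rt
Reagents that add atoms: butanoic anhydride, CCCC(=O)OC(=O)CCC
Why: DMAP-catalysed acylation of the single free benzylic hydroxyl should give the butanoate without disturbing the acetate.

**Compound list**

1 | 3,3-dimethylcyclobutane-1-carboxylic acid | OC(=O)C1CC(C)(C)C1 | starting material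
2 | (3,3-dimethylcyclobutyl)methanol | OCC1CC(C)(C)C1 | intermediate
3 | 3,3-dimethylcyclobutane-1-carbaldehyde | O=CC1CC(C)(C)C1 | intermediate
4 | 4-chlorobutanoyl chloride | ClCCCC(Cl)=O | starting material
5 | 4-chloro-N-methoxy-N-methylbutanamide | CON(C)C(=O)CCCCl | intermediate
6 | vinylmagnesium bromide | C=C[Mg]Br | starting material
7 | 6-chlorohex-1-en-3-one | C=CC(=O)CCCCl | intermediate
8 | 1-(6-chloro-3-oxohexyl)-3,3-dimethylcyclobutane-1-carbaldehyde | O=CC1(CCC(=O)CCCCl)CC(C)(C)C1 | intermediate (not isolated)
9 | 6-(2-chloroethyl)-2,2-dimethylspiro[3.5]non-5-en-7-one | O=C1CCC2(CC(C)(C)C2)C=C1CCCl | intermediate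
10 | (chloromethyl)isopropoxydimethylsilane | CC(C)O[Si](C)(C)CCl | starting material
11 | [(isopropoxydimethylsilyl)methyl]magnesium chloride | CC(C)O[Si](C)(C)C[Mg]Cl | intermediate (not isolated)
12 | {[6-(2-chloroethyl)-2,2-dimethyl-7-(trimethylsilyloxy)spiro[3.5]non-6-en-5-yl]methyl}dimethyl(propan-2-yloxy)silane, racemic | C[Si](C)(C)OC1=C(CCCl)C(C[Si](C)(C)OC(C)C)C2(CC1)CC(C)(C)C2 | intermediate
13 | trans-6-(2-chloroethyl)-5-{[dimethyl(propan-2-yloxy)silyl]methyl}-2,2-dimethylspiro[3.5]nonan-7-one, racemic | CC(C)O[Si](C)(C)C[C@@H]1[C@@H](CCCl)C(=O)CCC12CC(C)(C)C2 | intermediate (not isolated)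
14 | trans-6-(2-chloroethyl)-5-(hydroxymethyl)-2,2-dimethylspiro[3.5]nonan-7-one, racemic | OC[C@@H]1[C@@H](CCCl)C(=O)CCC12CC(C)(C)C2 | intermediate
15 | [trans-6-(2-chloroethyl)-2,2-dimethyl-7-oxospiro[3.5]nonan-5-yl]methyl acetate, racemic | CC(=O)OC[C@@H]1[C@@H](CCCl)C(=O)CCC12CC(C)(C)C2 | intermediate
16 | [6-(2-chloroethyl)-2,2-dimethyl-7-(trimethylsilyloxy)spiro[3.5]non-6-en-5-yl]methyl acetate, racemic | CC(=O)OCC1C(CCCl)=C(O[Si](C)(C)C)CCC12CC(C)(C)C2 | intermediate (not isolated)
17 | [6-(2-chloroethyl)-2,2-dimethyl-7-oxospiro[3.5]non-5-en-5-yl]methyl acetate | CC(=O)OCC1=C(CCCl)C(=O)CCC12CC(C)(C)C2 | intermediate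
18 | [6-(2-chloroethyl)-2,2-dimethyl-7-oxospiro[3.5]nona-5,8-dien-5-yl]methyl acetate | CC(=O)OCC1=C(CCCl)C(=O)C=CC12CC(C)(C)C2 | intermediate (key-step precursor)
19 | [5-(2-chloroethyl)-6-hydroxy-2,2-dimethyl-2,3-dihydro-1H-inden-4-yl]methyl acetate | CC(=O)OCc1c(CCCl)c(O)cc2CC(C)(C)Cc12 | intermediate (key-step product)
20 | [5-(2-chloroethyl)-2,2-dimethyl-6-(trifluoromethanesulfonyloxy)-2,3-dihydro-1H-inden-4-yl]methyl acetate | CC(=O)OCc1c(CCCl)c(OS(=O)(=O)C(F)(F)F)cc2CC(C)(C)Cc12 | intermediate
21 | (tributylstannyl)methanol | OC[Sn](CCCC)(CCCC)CCCC | starting material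
22 | [5-(2-chloroethyl)-6-(hydroxymethyl)-2,2-dimethyl-2,3-dihydro-1H-inden-4-yl]methyl acetate | CC(=O)OCc1c(CCCl)c(CO)cc2CC(C)(C)Cc12 | intermediate
23 | [4-(acetoxymethyl)-5-(2-chloroethyl)-2,2-dimethyl-2,3-dihydro-1H-inden-6-yl]methyl butanoate | CCCC(=O)OCc1cc2c(c(COC(C)=O)c1CCCl)CC(C)(C)C2 | target

**Step count**

Total: 14 steps. Longest linear sequence: 12 steps (steps 1, 2, 5–14, from acid 1); steps 3 and 4 form the two-step side branch to enone 7.

**Steps most likely to fail, with fallbacks**

1. Step 11 (key rearrangement). Acid strong enough to protonate the dienone may also send the shift to the acetoxymethyl-bearing carbon or ionise the benzylic acetate, and the electron-rich phenol could then be alkylated by the resulting cations. The fallback lowers the oxidation level of the carbonyl first, so that much weaker acid suffices and no phenol is formed. It sets out from 18. Addition of vinylmagnesium bromide 6 with CeCl3 (THF, −78 °C) to the dienone carbonyl should give the tertiary bis-allylic alcohol [6-(2-chloroethyl)-7-ethenyl-7-hydroxy-2,2-dimethylspiro[3.5]nona-5,8-dien-5-yl]methyl acetate F1. Catalytic camphorsulfonic acid (CH2Cl2, 0 °C) ionises it, and the same ring-expanding shift with loss of a proton (dienol–benzene rearrangement) should give [5-(2-chloroethyl)-6-ethenyl-2,2-dimethyl-2,3-dihydro-1H-inden-4-yl]methyl acetate F2. Ozonolysis (CH2Cl2/MeOH, −78 °C) with NaBH4 work-up cuts the vinyl group to the benzylic alcohol, and the route is rejoined at 22.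

2. Step 9 (first dehydrogenation). Silylation may occur on the less hindered C8 side instead of toward C6, and β-hydride elimination may run into the chloroethyl chain instead of taking the C5 hydrogen. The fallback reverses the order of the two dehydrogenations so that each enolisation has only one possible direction. It sets out from 15. LiN(SiMe3)2 with Me3SiCl as internal quench (THF, −78 °C) should take the C8 methylene to the kinetic enol silane [trans-6-(2-chloroethyl)-2,2-dimethyl-7-(trimethylsilyloxy)spiro[3.5]non-7-en-5-yl]methyl acetate F3. Pd(OAc)2 in MeCN then gives the C8=C9 enone [trans-6-(2-chloroethyl)-2,2-dimethyl-7-oxospiro[3.5]non-8-en-5-yl]methyl acetate F4. Me3SiOTf/Et3N can now enolise only toward C6 and gives the silyloxydiene [6-(2-chloroethyl)-2,2-dimethyl-7-(trimethylsilyloxy)spiro[3.5]nona-6,8-dien-5-yl]methyl acetate F5. A second Pd(OAc)2 oxidation rejoins the route at 18, bypassing 17.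

3. Step 6 (conjugate addition). The β-carbon is flanked by the spiro quaternary carbon and by the α-substituent, so the bulky silylmethyl copper species may add too slowly and 1,2-addition or enone oligomerisation may take over. The fallback uses a smaller sp2 nucleophile and unmasks the hydroxymethyl group by oxidative cleavage. It sets out from 9. Vinylmagnesium bromide 6 with CuBr·SMe2 and Me3SiCl (THF, −78 °C) should give the enol silane {[6-(2-chloroethyl)-5-ethenyl-2,2-dimethylspiro[3.5]non-6-en-7-yl]oxy}trimethylsilane F6. Dilute acid work-up hydrolyses it to trans-6-(2-chloroethyl)-5-ethenyl-2,2-dimethylspiro[3.5]nonan-7-one F7. Ozonolysis (CH2Cl2, −78 °C; Me2S) gives trans-6-(2-chloroethyl)-2,2-dimethyl-7-oxospiro[3.5]nonane-5-carbaldehyde F8. Aldehyde-selective reduction with NaBH(OAc)3 rejoins the route at 14, bypassing 12 and 13.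

**Further compounds**

F1 | step 11 | [6-(2-chloroethyl)-7-ethenyl-7-hydroxy-2,2-dimethylspiro[3.5]nona-5,8-dien-5-yl]methyl acetate, racemic | CC(=O)OCC1=C(CCCl)C(O)(C=C)C=CC12CC(C)(C)C2
F2 | step 11 | [5-(2-chloroethyl)-6-ethenyl-2,2-dimethyl-2,3-dihydro-1H-inden-4-yl]methyl acetate | CC(=O)OCc1c(CCCl)c(C=C)cc2CC(C)(C)Cc12
F3 | step 9 | [trans-6-(2-chloroethyl)-2,2-dimethyl-7-(trimethylsilyloxy)spiro[3.5]non-7-en-5-yl]methyl acetate, racemic | CC(=O)OC[C@@H]1[C@@H](CCCl)C(O[Si](C)(C)C)=CCC12CC(C)(C)C2
F4 | step 9 | [trans-6-(2-chloroethyl)-2,2-dimethyl-7-oxospiro[3.5]non-8-en-5-yl]methyl acetate, racemic | CC(=O)OC[C@@H]1[C@@H](CCCl)C(=O)C=CC12CC(C)(C)C2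
F5 | step 9 | [6-(2-chloroethyl)-2,2-dimethyl-7-(trimethylsilyloxy)spiro[3.5]nona-6,8-dien-5-yl]methyl acetate, racemic | CC(=O)OCC1C(CCCl)=C(O[Si](C)(C)C)C=CC12CC(C)(C)C2
F6 | step 6 | {[6-(2-chloroethyl)-5-ethenyl-2,2-dimethylspiro[3.5]non-6-en-7-yl]oxy}trimethylsilane, racemic | C[Si](C)(C)OC1=C(CCCl)C(C=C)C2(CC1)CC(C)(C)C2
F7 | step 6 | trans-6-(2-chloroethyl)-5-ethenyl-2,2-dimethylspiro[3.5]nonan-7-one, racemic | C=C[C@@H]1[C@@H](CCCl)C(=O)CCC12CC(C)(C)C2
F8 | step 6 | trans-6-(2-chloroethyl)-2,2-dimethyl-7-oxospiro[3.5]nonane-5-carbaldehyde, racemic | O=C[C@@H]1[C@@H](CCCl)C(=O)CCC12CC(C)(C)C2
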